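Assumption: the target is taken exactly as encoded in the SMILES; (R)-but-3-yn-2-ol, tributyl(trimethylsilyl)stannane and vinylboronic acid pinacol ester are bought. The route is a design and has not been run.

## Retrosynthetic overview

1. Last operations: global desilylation, and before it oxidative opening of a 2-methylfuran fused to the seven-membered ring, which unmasks the ring ketone and the Z-configured ene-dione.
2. The E-enol ester comes from an E-alkenyl boron species (copper-catalysed acyloxylation), itself made by cross-metathesis of a propenyl group.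
3. The seven-membered carbocycle is closed by an intramolecular Nozaki–Hiyama–Kishi addition of a Z-vinyl bromide to a neopentyl aldehyde, which also creates the ring carbinol.
4. Key union: copper-catalysed O-vinylation of a furan-bearing (R)-allylic alcohol (west half) with an E-vinyl iodide (east half), followed by Claisen rearrangement. This gives the quaternary/tertiary stereocentre pair and the aldehyde in one operation.
5. West half from 2-methylfuran, propargyl alcohol and (R)-but-3-yn-2-ol; east half from pent-4-ynoic acid (CBS reduction sets the side-chain carbinol). Ring order: furan bought in, carbocycle by chromium-mediated closure, furan ring opened last.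

## Route

Step 1
Reactants: 1 prop-2-yn-1-ol
Product: 2 tert-butyldimethyl(prop-2-yn-1-yloxy)silane
Conditions: TBSCl, imidazole, CH2Cl2, 0 °C to rt
Reagents that add atoms: tert-butyldimethylsilyl chloride, CC(C)(C)[Si](C)(C)Cl
Why: Standard silyl ether formation (protection) masks the oxygen that becomes the ring hydroxymethyl group until the last step.

Step 2
Reactants: 2 tert-butyldimethyl(prop-2-yn-1-yloxy)silane
Product: 3 tert-butyldimethyl{[(2Z)-2-(tributylstannyl)-3-(trimethylsilyl)prop-2-en-1-yl]oxy}silane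
Conditions: Me3SiSnBu3 (1.05 equiv), Pd(PPh3)4 (2 mol %), THF, 65 °C
Reagents that add atoms: tributyl(trimethylsilyl)stannane, CCCC[Sn](CCCC)(CCCC)[Si](C)(C)C
Why: Palladium-catalysed silylstannation adds Si–Sn syn across the terminal alkyne with tin on the internal and silicon on the terminal carbon, which fixes the cis relation used later for the Z-vinyl bromide.

Step 3
Reactants: 4 2-methylfuran
Product: 5 2-bromo-5-methylfuran
Conditions: NBS, DMF, 0 °C to rt
Reagents that add atoms: N-bromosuccinimide, O=C1CCC(=O)N1Br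
Why: Electrophilic aromatic bromination goes to the only free α-position of the furan.

Step 4
Reactants: 5 2-bromo-5-methylfuran
Product: 8 3-bromo-2-iodo-5-methylfuran, via 3-lithio-2-bromo-5-methylfuran 6 (not isolated), via 2-lithio-3-bromo-5-methylfuran 7 (not isolated)
Conditions: LiN(iPr)2 (1.1 equiv), THF, −78 °C, 1 h; then I2, −78 °C to rt
Reagents that add atoms: iodine, II
Why: Halogen dance: metalation next to bromine is followed by bromine/lithium interchange to the more stable α-lithio furan, which iodine traps to give an α-iodide/β-bromide pair of different reactivity.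

Step 5
Reactants: 8 3-bromo-2-iodo-5-methylfuran; 3 tert-butyldimethyl{[(2Z)-2-(tributylstannyl)-3-(trimethylsilyl)prop-2-en-1-yl]oxy}silane
Product: 9 {[(2Z)-2-(3-bromo-5-methylfuran-2-yl)-3-(trimethylsilyl)prop-2-en-1-yl]oxy}(tert-butyl)dimethylsilane
Conditions: Pd(PPh3)4 (5 mol %), CuI (10 mol %), CsF (2 equiv), DMF, 45 °C
Reagents that add atoms: none
Why: Stille coupling takes place at the α-iodide, far more reactive than the β-bromide, with retention of the stannane geometry, so the furan ends up cis to silicon.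

Step 6
Reactants: 9 {[(2Z)-2-(3-bromo-5-methylfuran-2-yl)-3-(trimethylsilyl)prop-2-en-1-yl]oxy}(tert-butyl)dimethylsilane; 10 (2R)-but-3-yn-2-ol
Product: 11 (2R)-4-{2-[(1Z)-3-[(tert-butyldimethylsilyl)oxy]-1-(trimethylsilyl)prop-1-en-2-yl]-5-methylfuran-3-yl}but-3-yn-2-ol
Conditions: PdCl2(MeCN)2 (3 mol %), XPhos (9 mol %), Cs2CO3 (2.5 equiv), MeCN, 70 °C
Reagents that add atoms: none
Why: Copper-free Sonogashira coupling of the remaining heteroaryl bromide with the terminal alkyne; the carbinol stereocentre is bought in and is not touched.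

Step 7
Reactants: 11 (2R)-4-{2-[(1Z)-3-[(tert-butyldimethylsilyl)oxy]-1-(trimethylsilyl)prop-1-en-2-yl]-5-methylfuran-3-yl}but-3-yn-2-ol
Product: 12 (2R,3Z)-4-{2-[(1Z)-3-[(tert-butyldimethylsilyl)oxy]-1-(trimethylsilyl)prop-1-en-2-yl]-5-methylfuran-3-yl}but-3-en-2-ol
Conditions: H2 (1 atm), Lindlar catalyst (Pd on CaCO3 poisoned with Pb(OAc)2), quinoline, EtOAc, rt
Reagents that add atoms: none
Why: Lindlar semihydrogenation delivers hydrogen syn to give the cis allylic alcohol, and the trisubstituted vinylsilane and the furan are not reduced.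

Step 8
Reactants: 12 (2R,3Z)-4-{2-[(1Z)-3-[(tert-butyldimethylsilyl)oxy]-1-(trimethylsilyl)prop-1-en-2-yl]-5-methylfuran-3-yl}but-3-en-2-ol
Product: 13 (2R,3Z)-4-{2-[(1Z)-1-bromo-3-[(tert-butyldimethylsilyl)oxy]prop-1-en-2-yl]-5-methylfuran-3-yl}but-3-en-2-ol
Conditions: NBS (1.05 equiv), MeCN, −20 to 0 °C, dark
Reagents that add atoms: N-bromosuccinimide, O=C1CCC(=O)N1Br
Why: ipso-Bromodesilylation of the furan-conjugated vinylsilane (β-silyl, furyl-stabilised cation) is the fastest electrophilic pathway and proceeds with retention, placing bromine cis to the furan.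

Step 9
Reactants: 14 pent-4-ynoic acid
Product: 15 N-methoxy-N-methylpent-4-ynamide
Conditions: CDI, CH2Cl2, rt; then MeNH(OMe)·HCl, rt
Reagents that add atoms: N,O-dimethylhydroxylamine hydrochloride, CNOC.Cl
Why: Amidation through the acyl imidazolide gives the Weinreb amide.

Step 10
Reactants: 15 N-methoxy-N-methylpent-4-ynamide
Product: 16 2-methylhept-1-en-6-yn-3-one
Conditions: isopropenylmagnesium bromide (2.3 equiv), THF, −78 to 0 °C; cold aq. HCl quench
Reagents that add atoms: isopropenylmagnesium bromide, CC(=C)[Mg]Br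
Why: Grignard addition to the Weinreb amide stops at the chelated tetrahedral intermediate (one equivalent is spent on the alkyne C–H) and releases the isopropenyl ketone on acidic work-up.

Step 11
Reactants: 16 2-methylhept-1-en-6-yn-3-one
Product: 17 (3R)-2-methylhept-1-en-6-yn-3-ol
Conditions: (S)-2-methyl-CBS-oxazaborolidine (20 mol %), catecholborane (1.5 equiv), toluene, −78 °C
Reagents that add atoms: none
Why: Corey–Bakshi–Shibata reduction with the isopropenyl group acting as the large substituent delivers hydride to one face and sets the (R)-carbinol of the side chain.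

Step 12
Reactants: 17 (3R)-2-methylhept-1-en-6-yn-3-ol
Product: 18 tert-butyldimethyl{[(3R)-2-methylhept-1-en-6-yn-3-yl]oxy}silane
Conditions: TBSCl, imidazole, DMF, rt
Reagents that add atoms: tert-butyldimethylsilyl chloride, CC(C)(C)[Si](C)(C)Cl
Why: Silyl protection of the allylic alcohol, needed for the organoaluminium and copper steps that follow.

Step 13
Reactants: 18 tert-butyldimethyl{[(3R)-2-methylhept-1-en-6-yn-3-yl]oxy}silane
Product: 20 tert-butyl{[(3R,6E)-7-iodo-2,6-dimethylhepta-1,6-dien-3-yl]oxy}dimethylsilane, via alkenyl(dimethyl)alane 19 (not isolated)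
Conditions: Me3Al (2.5 equiv), Cp2ZrCl2 (25 mol %), CH2Cl2, 0 °C to rt; then I2, THF, −30 to 0 °C
Reagents that add atoms: trimethylaluminium, C[Al](C)C; iodine, II
Why: Negishi zirconium-catalysed carboalumination adds methyl and aluminium syn with aluminium at the terminus, and iodinolysis with retention gives the E-iodide whose methyl group is cis to iodine.

Step 14
Reactants: 13 (2R,3Z)-4-{2-[(1Z)-1-bromo-3-[(tert-butyldimethylsilyl)oxy]prop-1-en-2-yl]-5-methylfuran-3-yl}but-3-en-2-ol; 20 tert-butyl{[(3R,6E)-7-iodo-2,6-dimethylhepta-1,6-dien-3-yl]oxy}dimethylsilane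
Product: 22 (2R,5R)-2-[(1S,2E)-1-{2-[(1Z)-1-bromo-3-[(tert-butyldimethylsilyl)oxy]prop-1-en-2-yl]-5-methylfuran-3-yl}but-2-en-1-yl]-5-[(tert-butyldimethylsilyl)oxy]-2,6-dimethylhept-6-enal, via allyl vinyl ether 21 (not isolated)
Conditions: CuI (10 mol %), 3,4,7,8-tetramethyl-1,10-phenanthroline (20 mol %), Cs2CO3 (2 equiv), o-xylene, 90 °C; then 140 °C
Reagents that add atoms: none
Why: Ullmann-type C–O coupling of the vinyl iodide (the hindered vinyl bromide is left) with retention, then Claisen rearrangement through a chair in which the carbinol methyl is equatorial and the cis-furyl group and the enol-ether methyl are axial, so the (R)-carbinol is transferred into the (2R) quaternary centre and the (1S) furyl-bearing centre while the E-propenyl group and the aldehyde are formed.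

Step 15
Reactants: 22 (2R,5R)-2-[(1S,2E)-1-{2-[(1Z)-1-bromo-3-[(tert-butyldimethylsilyl)oxy]prop-1-en-2-yl]-5-methylfuran-3-yl}but-2-en-1-yl]-5-[(tert-butyldimethylsilyl)oxy]-2,6-dimethylhept-6-enal
Product: 24 (4R,5R,6S)-8-{[(tert-butyldimethylsilyl)oxy]methyl}-5-{(3R)-3-[(tert-butyldimethylsilyl)oxy]-4-methylpent-4-en-1-yl}-2,5-dimethyl-4-[(1E)-prop-1-en-1-yl]-5,6-dihydro-4H-cyclohepta[b]furan-6-ol, via alkenylchromium dichloride 23 (not isolated)
Conditions: CrCl2 (8 equiv), NiCl2 (5 mol %), DMSO/THF, 5 mM, rt to 45 °C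
Reagents that add atoms: none
Why: Intramolecular Nozaki–Hiyama–Kishi addition closes the seven-membered ring with retention of the olefin geometry, and the chromium alkoxide is expected to develop on the face away from the neighbouring propenyl group, giving the (6S)-alcohol trans to it.

Step 16
Reactants: 24 (4R,5R,6S)-8-{[(tert-butyldimethylsilyl)oxy]methyl}-5-{(3R)-3-[(tert-butyldimethylsilyl)oxy]-4-methylpent-4-en-1-yl}-2,5-dimethyl-4-[(1E)-prop-1-en-1-yl]-5,6-dihydro-4H-cyclohepta[b]furan-6-ol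
Product: 25 (4R,5R,6S)-8-{[(tert-butyldimethylsilyl)oxy]methyl}-5-{(3R)-3-[(tert-butyldimethylsilyl)oxy]-4-methylpent-4-en-1-yl}-2,5-dimethyl-4-[(E)-2-(4,4,5,5-tetramethyl-1,3,2-dioxaborolan-2-yl)ethenyl]-5,6-dihydro-4H-cyclohepta[b]furan-6-ol
Conditions: vinylboronic acid pinacol ester (6 equiv), second-generation Hoveyda–Grubbs catalyst (10 mol %), CH2Cl2, 40 °C
Reagents that add atoms: vinylboronic acid pinacol ester, C=CB1OC(C)(C)C(C)(C)O1
Why: E-selective olefin cross-metathesis exchanges the methyl-capped end of the propenyl group for the boryl-substituted carbon, while the trisubstituted ring olefin and the 1,1-disubstituted olefin next to the silyl ether are too hindered to engage.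

Step 17
Reactants: 25 (4R,5R,6S)-8-{[(tert-butyldimethylsilyl)oxy]methyl}-5-{(3R)-3-[(tert-butyldimethylsilyl)oxy]-4-methylpent-4-en-1-yl}-2,5-dimethyl-4-[(E)-2-(4,4,5,5-tetramethyl-1,3,2-dioxaborolan-2-yl)ethenyl]-5,6-dihydro-4H-cyclohepta[b]furan-6-ol
Product: 26 potassium {(E)-2-[(4R,5R,6S)-8-{[(tert-butyldimethylsilyl)oxy]methyl}-5-{(3R)-3-[(tert-butyldimethylsilyl)oxy]-4-methylpent-4-en-1-yl}-6-hydroxy-2,5-dimethyl-5,6-dihydro-4H-cyclohepta[b]furan-4-yl]ethenyl}trifluoroborate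
Conditions: KHF2 (4.5 equiv), MeOH/H2O, rt
Reagents that add atoms: potassium hydrogen difluoride, F.[F-].[K+]
Why: Ligand exchange at boron turns the pinacol boronate into the trifluoroborate needed for the copper coupling without touching the olefin geometry.

Step 18
Reactants: 26 potassium {(E)-2-[(4R,5R,6S)-8-{[(tert-butyldimethylsilyl)oxy]methyl}-5-{(3R)-3-[(tert-butyldimethylsilyl)oxy]-4-methylpent-4-en-1-yl}-6-hydroxy-2,5-dimethyl-5,6-dihydro-4H-cyclohepta[b]furan-4-yl]ethenyl}trifluoroborate; 27 3-methylbut-2-enoic acid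
Product: 28 (E)-2-[(4R,5R,6S)-8-{[(tert-butyldimethylsilyl)oxy]methyl}-5-{(3R)-3-[(tert-butyldimethylsilyl)oxy]-4-methylpent-4-en-1-yl}-6-hydroxy-2,5-dimethyl-5,6-dihydro-4H-cyclohepta[b]furan-4-yl]ethenyl 3-methylbut-2-enoate
Conditions: CuBr (10 mol %), DMAP (20 mol %), 4 Å MS, O2 (1 atm), MeCN, 60 °C
Reagents that add atoms: none
Why: Copper-catalysed oxidative (Chan–Lam-type) C–O coupling of the alkenyltrifluoroborate with the carboxylic acid proceeds with retention and gives the E-enol ester, the acid being a far better partner than the hindered secondary alcohol.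

Step 19
Reactants: 28 (E)-2-[(4R,5R,6S)-8-{[(tert-butyldimethylsilyl)oxy]methyl}-5-{(3R)-3-[(tert-butyldimethylsilyl)oxy]-4-methylpent-4-en-1-yl}-6-hydroxy-2,5-dimethyl-5,6-dihydro-4H-cyclohepta[b]furan-4-yl]ethenyl 3-methylbut-2-enoate
Product: 29 (E)-2-[(1R,2R,3S,7Z)-5-{[(tert-butyldimethylsilyl)oxy]methyl}-2-{(3R)-3-[(tert-butyldimethylsilyl)oxy]-4-methylpent-4-en-1-yl}-3-hydroxy-2-methyl-6-oxo-7-(2-oxopropylidene)cyclohept-4-en-1-yl]ethenyl 3-methylbut-2-enoate
Conditions: NBS (1.05 equiv), NaHCO3, acetone/H2O, −20 °C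
Reagents that add atoms: water, O
Why: Oxidative ring opening of the electron-rich trisubstituted furan (bromination, hydration, loss of HBr) gives the ene-dione with both carbonyls on the same side, so the ring enone and the Z-configured 2-oxopropylidene appear together.

Step 20
Reactants: 29 (E)-2-[(1R,2R,3S,7Z)-5-{[(tert-butyldimethylsilyl)oxy]methyl}-2-{(3R)-3-[(tert-butyldimethylsilyl)oxy]-4-methylpent-4-en-1-yl}-3-hydroxy-2-methyl-6-oxo-7-(2-oxopropylidene)cyclohept-4-en-1-yl]ethenyl 3-methylbut-2-enoate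
Product: 30 (E)-2-[(1R,2R,3S,7Z)-3-hydroxy-5-(hydroxymethyl)-2-[(3R)-3-hydroxy-4-methylpent-4-en-1-yl]-2-methyl-6-oxo-7-(2-oxopropylidene)cyclohept-4-en-1-yl]ethenyl 3-methylbut-2-enoate
Conditions: HF·pyridine, pyridine, THF, 0 °C to rt
Reagents that add atoms: none
Why: Buffered fluoride desilylation removes the two allylic silyl ethers under mildly acidic conditions that the enol ester and the ene-dione tolerate.

## Compound list

1 | prop-2-yn-1-ol | C#CCO | starting material
2 | tert-butyldimethyl(prop-2-yn-1-yloxy)silane | C#CCO[Si](C)(C)C(C)(C)C | intermediate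
3 | tert-butyldimethyl{[(2Z)-2-(tributylstannyl)-3-(trimethylsilyl)prop-2-en-1-yl]oxy}silane | C[Si](C)(C)/C=C(/CO[Si](C)(C)C(C)(C)C)[Sn](CCCC)(CCCC)CCCC | intermediate
4 | 2-methylfuran | Cc1ccco1 | starting material
5 | 2-bromo-5-methylfuran | Cc1ccc(Br)o1 | intermediate
6 | (2-bromo-5-methylfuran-3-yl)lithium | Cc1cc([Li])c(Br)o1 | intermediate
7 | (3-bromo-5-methylfuran-2-yl)lithium | Cc1cc(Br)c([Li])o1 | intermediate
8 | 3-bromo-2-iodo-5-methylfuran | Cc1cc(Br)c(I)o1 | intermediate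
9 | {[(2Z)-2-(3-bromo-5-methylfuran-2-yl)-3-(trimethylsilyl)prop-2-en-1-yl]oxy}(tert-butyl)dimethylsilane | Cc1cc(Br)c(/C(CO[Si](C)(C)C(C)(C)C)=C\[Si](C)(C)C)o1 | intermediate
10 | (2R)-but-3-yn-2-ol | C[C@@H](O)C#C | starting material
11 | (2R)-4-{2-[(1Z)-3-[(tert-butyldimethylsilyl)oxy]-1-(trimethylsilyl)prop-1-en-2-yl]-5-methylfuran-3-yl}but-3-yn-2-ol | C[C@@H](O)C#Cc1cc(C)oc1/C(CO[Si](C)(C)C(C)(C)C)=C\[Si](C)(C)C | intermediate
12 | (2R,3Z)-4-{2-[(1Z)-3-[(tert-butyldimethylsilyl)oxy]-1-(trimethylsilyl)prop-1-en-2-yl]-5-methylfuran-3-yl}but-3-en-2-ol | C[C@@H](O)/C=C\c1cc(C)oc1/C(CO[Si](C)(C)C(C)(C)C)=C\[Si](C)(C)C | intermediate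
13 | (2R,3Z)-4-{2-[(1Z)-1-bromo-3-[(tert-butyldimethylsilyl)oxy]prop-1-en-2-yl]-5-methylfuran-3-yl}but-3-en-2-ol | C[C@@H](O)/C=C\c1cc(C)oc1/C(CO[Si](C)(C)C(C)(C)C)=C\Br | intermediate
14 | pent-4-ynoic acid | C#CCCC(=O)O | starting material
15 | N-methoxy-N-methylpent-4-ynamide | C#CCCC(=O)N(C)OC | intermediate
16 | 2-methylhept-1-en-6-yn-3-one | C=C(C)C(=O)CCC#C | intermediate
17 | (3R)-2-methylhept-1-en-6-yn-3-ol | C=C(C)[C@H](O)CCC#C | intermediate
18 | tert-butyldimethyl{[(3R)-2-methylhept-1-en-6-yn-3-yl]oxy}silane | C=C(C)[C@H](O[Si](C)(C)C(C)(C)C)CCC#C | intermediate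
19 | {(1E,5R)-5-[(tert-butyldimethylsilyl)oxy]-2,6-dimethylhepta-1,6-dien-1-yl}dimethylalane | C=C(C)[C@H](O[Si](C)(C)C(C)(C)C)CC/C(C)=C/[Al](C)C | intermediate
20 | tert-butyl{[(3R,6E)-7-iodo-2,6-dimethylhepta-1,6-dien-3-yl]oxy}dimethylsilane | C=C(C)[C@H](O[Si](C)(C)C(C)(C)C)CC/C(C)=C/I | intermediate
21 | tert-butyl({(3R,6E)-7-{[(2R,3Z)-4-{2-[(1Z)-1-bromo-3-[(tert-butyldimethylsilyl)oxy]prop-1-en-2-yl]-5-methylfuran-3-yl}but-3-en-2-yl]oxy}-2,6-dimethylhepta-1,6-dien-3-yl}oxy)dimethylsilane (allyl vinyl ether) | C=C(C)[C@H](O[Si](C)(C)C(C)(C)C)CC/C(C)=C/O[C@H](C)/C=C\c1cc(C)oc1/C(CO[Si](C)(C)C(C)(C)C)=C\Br | intermediate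
22 | (2R,5R)-2-[(1S,2E)-1-{2-[(1Z)-1-bromo-3-[(tert-butyldimethylsilyl)oxy]prop-1-en-2-yl]-5-methylfuran-3-yl}but-2-en-1-yl]-5-[(tert-butyldimethylsilyl)oxy]-2,6-dimethylhept-6-enal | C=C(C)[C@H](O[Si](C)(C)C(C)(C)C)CC[C@@](C)(C=O)[C@@H](/C=C/C)c1cc(C)oc1/C(CO[Si](C)(C)C(C)(C)C)=C\Br | intermediate
23 | alkenylchromium dichloride derived from 22 (CrCl2 group of trivalent chromium in place of bromine, same geometry) | C=C(C)[C@H](O[Si](C)(C)C(C)(C)C)CC[C@@](C)(C=O)[C@@H](/C=C/C)c1cc(C)oc1/C(CO[Si](C)(C)C(C)(C)C)=C\[Cr](Cl)Cl | intermediate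
24 | (4R,5R,6S)-8-{[(tert-butyldimethylsilyl)oxy]methyl}-5-{(3R)-3-[(tert-butyldimethylsilyl)oxy]-4-methylpent-4-en-1-yl}-2,5-dimethyl-4-[(1E)-prop-1-en-1-yl]-5,6-dihydro-4H-cyclohepta[b]furan-6-ol | C=C(C)[C@H](O[Si](C)(C)C(C)(C)C)CC[C@@]1(C)[C@@H](O)C=C(CO[Si](C)(C)C(C)(C)C)c2oc(C)cc2[C@@H]1/C=C/C | intermediate
25 | (4R,5R,6S)-8-{[(tert-butyldimethylsilyl)oxy]methyl}-5-{(3R)-3-[(tert-butyldimethylsilyl)oxy]-4-methylpent-4-en-1-yl}-2,5-dimethyl-4-[(E)-2-(4,4,5,5-tetramethyl-1,3,2-dioxaborolan-2-yl)ethenyl]-5,6-dihydro-4H-cyclohepta[b]furan-6-ol | C=C(C)[C@H](O[Si](C)(C)C(C)(C)C)CC[C@@]1(C)[C@@H](O)C=C(CO[Si](C)(C)C(C)(C)C)c2oc(C)cc2[C@@H]1/C=C/B3OC(C)(C)C(C)(C)O3 | intermediate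
26 | potassium {(E)-2-[(4R,5R,6S)-8-{[(tert-butyldimethylsilyl)oxy]methyl}-5-{(3R)-3-[(tert-butyldimethylsilyl)oxy]-4-methylpent-4-en-1-yl}-6-hydroxy-2,5-dimethyl-5,6-dihydro-4H-cyclohepta[b]furan-4-yl]ethenyl}trifluoroborate | C=C(C)[C@H](O[Si](C)(C)C(C)(C)C)CC[C@@]1(C)[C@@H](O)C=C(CO[Si](C)(C)C(C)(C)C)c2oc(C)cc2[C@@H]1/C=C/[B-](F)(F)F.[K+] | intermediate
27 | 3-methylbut-2-enoic acid | CC(C)=CC(=O)O | starting material
28 | (E)-2-[(4R,5R,6S)-8-{[(tert-butyldimethylsilyl)oxy]methyl}-5-{(3R)-3-[(tert-butyldimethylsilyl)oxy]-4-methylpent-4-en-1-yl}-6-hydroxy-2,5-dimethyl-5,6-dihydro-4H-cyclohepta[b]furan-4-yl]ethenyl 3-methylbut-2-enoate | C=C(C)[C@H](O[Si](C)(C)C(C)(C)C)CC[C@@]1(C)[C@@H](O)C=C(CO[Si](C)(C)C(C)(C)C)c2oc(C)cc2[C@@H]1/C=C/OC(=O)C=C(C)C | intermediate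
29 | (E)-2-[(1R,2R,3S,7Z)-5-{[(tert-butyldimethylsilyl)oxy]methyl}-2-{(3R)-3-[(tert-butyldimethylsilyl)oxy]-4-methylpent-4-en-1-yl}-3-hydroxy-2-methyl-6-oxo-7-(2-oxopropylidene)cyclohept-4-en-1-yl]ethenyl 3-methylbut-2-enoate | C=C(C)[C@H](O[Si](C)(C)C(C)(C)C)CC[C@@]1(C)[C@@H](O)C=C(CO[Si](C)(C)C(C)(C)C)C(=O)/C(=C\C(C)=O)[C@@H]1/C=C/OC(=O)C=C(C)C | intermediate
30 | (E)-2-[(1R,2R,3S,7Z)-3-hydroxy-5-(hydroxymethyl)-2-[(3R)-3-hydroxy-4-methylpent-4-en-1-yl]-2-methyl-6-oxo-7-(2-oxopropylidene)cyclohept-4-en-1-yl]ethenyl 3-methylbut-2-enoate | C=C(C)[C@H](O)CC[C@@]1(C)[C@@H](O)C=C(CO)C(=O)/C(=C\C(C)=O)[C@@H]1/C=C/OC(=O)C=C(C)C | target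

## Step count and risks

Total step count: 20.
Longest linear sequence: 13 steps (steps 1, 2, 5, 6, 7, 8, then 14 to 20; the branch from 2-methylfuran through steps 3 and 4 is equally long, the east branch through steps 9 to 13 gives 12).

The three steps most likely to fail:

**Step 14** (copper-catalysed O-vinylation and Claisen rearrangement). A hindered trisubstituted vinyl iodide has to couple with a secondary allylic alcohol without the vinyl bromide of 13 taking part, and the rearrangement then has to build a quaternary centre at 140 °C. The fallback sets out from 20. Iodine–lithium exchange (t-BuLi, Et2O, −78 °C) and trapping with 2-isopropoxy-4,4,5,5-tetramethyl-1,3,2-dioxaborolane gives tert-butyl{[(3R,6E)-2,6-dimethyl-7-(4,4,5,5-tetramethyl-1,3,2-dioxaborolan-2-yl)hepta-1,6-dien-3-yl]oxy}dimethylsilane F1. This is joined to 13 by an oxidative Chan–Lam-type etherification (Cu(OAc)2, Et3N, CH2Cl2, air, rt), under which a vinyl bromide is inert. The allyl vinyl ether 21 is isolated this time and heated alone in toluene at 140 °C, and the fallback comes back to the route at 22.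

**Step 15** (chromium-mediated ring closure). A seven-membered ring is closed from a vinyl bromide, and the configuration of the new carbinol rests on substrate control only. The fallback sets out from 22. The cyclisation is run as before; if it gives mainly or partly the epimeric alcohol (4R,5R,6R)-8-{[(tert-butyldimethylsilyl)oxy]methyl}-5-{(3R)-3-[(tert-butyldimethylsilyl)oxy]-4-methylpent-4-en-1-yl}-2,5-dimethyl-4-[(1E)-prop-1-en-1-yl]-5,6-dihydro-4H-cyclohepta[b]furan-6-ol F2, the crude alcohol is oxidised with Dess–Martin periodinane to (4S,5R)-8-{[(tert-butyldimethylsilyl)oxy]methyl}-5-{(3R)-3-[(tert-butyldimethylsilyl)oxy]-4-methylpent-4-en-1-yl}-2,5-dimethyl-4-[(1E)-prop-1-en-1-yl]-4,5-dihydro-6H-cyclohepta[b]furan-6-one F3. This enone is reduced under reagent control with (R)-2-methyl-CBS-oxazaborolidine and catecholborane (the quaternary carbon acting as the large group), and the fallback comes back at 24.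

**Step 18** (copper-catalysed acyloxylation). The method is proven only on simple alkenyltrifluoroborates, and here it has to work under oxygen at 60 °C next to an electron-rich furan and a free allylic alcohol. The fallback sets out from 25. Treatment with NaOH and I2 in THF/H2O at 0 °C gives, with retention, (4R,5R,6S)-8-{[(tert-butyldimethylsilyl)oxy]methyl}-5-{(3R)-3-[(tert-butyldimethylsilyl)oxy]-4-methylpent-4-en-1-yl}-4-[(E)-2-iodoethenyl]-2,5-dimethyl-5,6-dihydro-4H-cyclohepta[b]furan-6-ol F4. This is coupled with acid 27 in a non-oxidative Ullmann-type vinylation of the carboxylate (CuI, 3,4,7,8-tetramethyl-1,10-phenanthroline, Cs2CO3, toluene, 80 °C), and the fallback comes back at 28.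

## Further compounds

F1 | step 14 | tert-butyl{[(3R,6E)-2,6-dimethyl-7-(4,4,5,5-tetramethyl-1,3,2-dioxaborolan-2-yl)hepta-1,6-dien-3-yl]oxy}dimethylsilane | C=C(C)[C@H](O[Si](C)(C)C(C)(C)C)CC/C(C)=C/B1OC(C)(C)C(C)(C)O1
F2 | step 15 | (4R,5R,6R)-8-{[(tert-butyldimethylsilyl)oxy]methyl}-5-{(3R)-3-[(tert-butyldimethylsilyl)oxy]-4-methylpent-4-en-1-yl}-2,5-dimethyl-4-[(1E)-prop-1-en-1-yl]-5,6-dihydro-4H-cyclohepta[b]furan-6-ol | C=C(C)[C@H](O[Si](C)(C)C(C)(C)C)CC[C@@]1(C)[C@H](O)C=C(CO[Si](C)(C)C(C)(C)C)c2oc(C)cc2[C@@H]1/C=C/C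
F3 | step 15 | (4S,5R)-8-{[(tert-butyldimethylsilyl)oxy]methyl}-5-{(3R)-3-[(tert-butyldimethylsilyl)oxy]-4-methylpent-4-en-1-yl}-2,5-dimethyl-4-[(1E)-prop-1-en-1-yl]-4,5-dihydro-6H-cyclohepta[b]furan-6-one | C=C(C)[C@H](O[Si](C)(C)C(C)(C)C)CC[C@@]1(C)C(=O)C=C(CO[Si](C)(C)C(C)(C)C)c2oc(C)cc2[C@@H]1/C=C/C
F4 | step 18 | (4R,5R,6S)-8-{[(tert-butyldimethylsilyl)oxy]methyl}-5-{(3R)-3-[(tert-butyldimethylsilyl)oxy]-4-methylpent-4-en-1-yl}-4-[(E)-2-iodoethenyl]-2,5-dimethyl-5,6-dihydro-4H-cyclohepta[b]furan-6-ol | C=C(C)[C@H](O[Si](C)(C)C(C)(C)C)CC[C@@]1(C)[C@@H](O)C=C(CO[Si](C)(C)C(C)(C)C)c2oc(C)cc2[C@@H]1/C=C/I
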